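A direct plan would keep the six-membered ring from an anisole: Birch reduction, then an (E)-2-alkylhept-2-enoate arm built by a Z-selective iodo-olefination and an alkyl–alkenyl cross-coupling (ester A1). A thermal intramolecular ene reaction would then close the cyclopentane onto the dihydroanisole to give spiro ester A2. The ester would be cut down to the C6′ methyl before the enone is unmasked and reduced.
Its weakest steps would be:
- the ene ring closure, which would need about 200 °C on a heat- and acid-sensitive dienol ether, and whose face of attack (hence C1, C5 and C6′) would hang on one methyl-bearing centre in the tether;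
- the olefination/cross-coupling pair, because any E/Z leakage in the trisubstituted enoate would be copied into C6′;
- the three-step removal of the ester oxygen (reduction, sulfonylation, hydride displacement), which would add length without adding complexity.

The cyclopentane of the target, with C1, C4 and the C6′ methyl, is the carbon skeleton of an iridoid, so the spirocycle is cut across the six-membered ring back to dihydronepetalactone (2), made by hydrogenating natural nepetalactone. The key step is an angular C-alkylation of the lactone enolate on the convex face: it makes the C5–C6 bond and the quaternary spiro centre in one operation, under control of the cis ring fusion. The lactone then serves twice, its carbonyl carbon becoming C10 and its alkoxy carbon C5′, and an aldol condensation closes the cyclohexenone last. No ene closure, no geometry-defined enoate and no ester-to-methyl sequence are needed.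

Key step: step 2

Remark: (4aS,7S,7aR)-nepetalactone, the main constituent of commercial catnip oil, is taken as a purchasable starting material.
Remark: C1–C10 are the atoms of the spiro[4.5]decane core of the target (C5 spiro, C7 carbinol); C1′–C6′ are the chain atoms counted from the acetoxymethylene carbon (C6′ is bonded to C1).

Step 1
Reactants: 1 (4aS,7S,7aR)-4,7-dimethyl-5,6,7,7a-tetrahydrocyclopenta[c]pyran-1(4aH)-one (nepetalactone)
Product: 2 (4S,4aR,7S,7aR)-4,7-dimethylhexahydrocyclopenta[c]pyran-1(3H)-one (dihydronepetalactone)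
Conditions: H2 (3 atm), Pd/SrCO3 (5 wt % Pd), EtOH, rt
Reagents that add atoms: none
Why: Heterogeneous catalytic hydrogenation of the enol ether double bond, in which hydrogen should add to the convex face of the cis-fused bicycle (syn to the hydrogen on C1), so that the C6′ methyl ends on the concave face and C6′ is set; the neutral support limits hydrogenolysis of the enol ester C–O bond.

Step 2
Reactants: 2 (4S,4aR,7S,7aR)-4,7-dimethylhexahydrocyclopenta[c]pyran-1(3H)-one; 3 1-bromobut-2-yne
Product: 4 (4S,4aR,7S,7aR)-7a-(but-2-yn-1-yl)-4,7-dimethylhexahydrocyclopenta[c]pyran-1(3H)-one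
Conditions: LiN(i-Pr)2, THF, −78 °C; then 3, DMPU, −78 to −20 °C
Reagents that add atoms: none
Why: Ester-enolate C-alkylation, an SN2 displacement on a propargylic bromide by the lithium enolate formed at the ring-fusion carbon, which makes the C5–C6 bond and the quaternary spiro carbon. The closest known reaction type is the angular alkylation of cis-fused bicyclic lactone and ketone enolates, which returns the cis ring fusion. No ring is closed here; the step fixes the carbon on which the six-membered ring is closed in step 10, and the but-2-ynyl group is a masked 2-oxobutyl arm (C6–C7–C8 plus the C8 methyl). The new stereocentre C5 is controlled by the bicycle: the electrophile should enter on the convex face, syn to the hydrogen on C1 and anti to the C6′ methyl, which the lactone ring holds pseudoaxial on the concave face, 1,3 to C5. This places C6 cis to the C4 methyl and leaves the lactone carbonyl (the future C10) cis to the C1 side chain. The selectivities needed are face selectivity against the opposing vicinal C4 methyl and C- over O-alkylation; the folded cis-fused enolate and the small, soft propargylic electrophile should secure them.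

Step 3
Reactants: 4 (4S,4aR,7S,7aR)-7a-(but-2-yn-1-yl)-4,7-dimethylhexahydrocyclopenta[c]pyran-1(3H)-one
Product: 5 (4S,4aR,7S,7aR)-7a-(but-2-yn-1-yl)-4,7-dimethyloctahydrocyclopenta[c]pyran-1-ol (both anomers)
Conditions: i-Bu2AlH, CH2Cl2, −78 °C; Rochelle salt work-up
Reagents that add atoms: none
Why: Partial hydride reduction of the δ-lactone stops at the lactol because the tetrahedral aluminate is stable at −78 °C, and the internal alkyne is inert.

Step 4
Reactants: 5 (4S,4aR,7S,7aR)-7a-(but-2-yn-1-yl)-4,7-dimethyloctahydrocyclopenta[c]pyran-1-ol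
Product: 6 (2S)-2-[(1R,2R,3S)-2-(but-2-yn-1-yl)-2-(2-methoxyethenyl)-3-methylcyclopentyl]propan-1-ol (E/Z mixture)
Conditions: Ph3P(CH2OMe)Cl (4 equiv), KN(SiMe3)2, THF, 0 °C to 40 °C
Reagents that add atoms: (methoxymethyl)triphenylphosphonium chloride COC[P+](c1ccccc1)(c1ccccc1)c1ccccc1.[Cl-]
Why: Wittig methoxymethylenation of the open hydroxy-aldehyde form of the lactol turns the former lactone carbonyl carbon into C10 of an enol ether (a masked C9 aldehyde) and frees the C5′ hydroxyl in the same step, so the two ends of the lactone are told apart without a protecting group.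

Step 5
Reactants: 6 (2S)-2-[(1R,2R,3S)-2-(but-2-yn-1-yl)-2-(2-methoxyethenyl)-3-methylcyclopentyl]propan-1-ol
Product: 7 (2S)-2-[(1R,2R,3S)-2-(but-2-yn-1-yl)-2-(2-methoxyethenyl)-3-methylcyclopentyl]propyl 4-methylbenzenesulfonate
Conditions: TsCl, Et3N, DMAP (cat.), CH2Cl2, 0 °C to rt
Reagents that add atoms: p-toluenesulfonyl chloride Cc1ccc(cc1)S(Cl)(=O)=O
Why: Sulfonylation of the only hydroxyl in an amine-buffered medium should leave the acid-labile enol ether intact.

Step 6
Reactants: 8 (R)-3-bromo-2-methylpropan-1-ol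
Product: 9 (R)-(3-bromo-2-methylpropoxy)(tert-butyl)diphenylsilane
Conditions: t-BuPh2SiCl, imidazole, CH2Cl2, rt
Reagents that add atoms: tert-butyl(chloro)diphenylsilane CC(C)(C)[Si](Cl)(c1ccccc1)c1ccccc1
Why: Imidazole-promoted silylation gives a primary silyl ether that withstands Grignard formation, dilute aqueous acid and mild base.

Step 7
Reactants: 9 (R)-(3-bromo-2-methylpropoxy)(tert-butyl)diphenylsilane
Product: 11 (S)-4-[(tert-butyldiphenylsilyl)oxy]-3-methylbutan-1-ol, via Grignard reagent 10 (not isolated)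
Conditions: Mg, THF, reflux; then (CH2O)n, 0 °C to rt; aq. NH4Cl
Reagents that add atoms: paraformaldehyde (as formaldehyde) C=O
Why: Grignard addition to formaldehyde lengthens the chain by one carbon (C4′) without touching the stereocentre, whose descriptor changes only through the priority rules.

Step 8
Reactants: 11 (S)-4-[(tert-butyldiphenylsilyl)oxy]-3-methylbutan-1-ol
Product: 12 (S)-(4-bromo-2-methylbutoxy)(tert-butyl)diphenylsilane
Conditions: CBr4, PPh3, CH2Cl2, 0 °C
Reagents that add atoms: tetrabromomethane BrC(Br)(Br)Br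
Why: Appel bromination converts the primary alcohol to the bromide under neutral conditions that spare the silyl ether.

Step 9
Reactants: 12 (S)-(4-bromo-2-methylbutoxy)(tert-butyl)diphenylsilane; 7 (2S)-2-[(1R,2R,3S)-2-(but-2-yn-1-yl)-2-(2-methoxyethenyl)-3-methylcyclopentyl]propyl 4-methylbenzenesulfonate
Product: 14 tert-butyl{[(2S,6R)-6-[(1R,2R,3S)-2-(but-2-yn-1-yl)-2-(2-methoxyethenyl)-3-methylcyclopentyl]-2-methylheptyl]oxy}diphenylsilane, via Grignard reagent 13 (not isolated)
Conditions: Mg, THF, 40 °C; then 7, Li2CuCl4 (5 mol %), THF, −20 °C to rt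
Reagents that add atoms: none
Why: Copper-catalysed coupling of a primary alkyl Grignard reagent with a primary tosylate, the standard way to extend β-branched chains such as steroid C22 tosylates, forms C4′–C5′ without touching C6′ or C2′, and the enol ether and internal alkyne are inert to it.

Step 10
Reactants: 14 tert-butyl{[(2S,6R)-6-[(1R,2R,3S)-2-(but-2-yn-1-yl)-2-(2-methoxyethenyl)-3-methylcyclopentyl]-2-methylheptyl]oxy}diphenylsilane
Product: 17 (1R,4S,5S)-1-[(2R,6S)-7-[(tert-butyldiphenylsilyl)oxy]-6-methylheptan-2-yl]-4,8-dimethylspiro[4.5]dec-8-en-7-one, via alkynal 15 (not isolated), via keto aldehyde 16 (not isolated)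
Conditions: p-TsOH·H2O (0.2 equiv), THF/H2O (10:1), rt; then (Ph3P)AuNTf2 (3 mol %), 50 °C; then KOH, MeOH, 0 °C to rt
Reagents that add atoms: water O
Why: Acid hydrolysis of the enol ether frees the C9 aldehyde, gold-catalysed hydration of the alkyne is steered to C7 by 6-exo attack of the aldehyde oxygen (carbonyl-assisted hydration of a 5-alkynyl carbonyl compound to a 1,5-dicarbonyl), and base then effects the intramolecular aldol condensation of the ethyl-ketone carbon C8 on C9, the only enolate–carbonyl pairing that gives an unstrained ring, to form the conjugated C8=C9 enone.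

Step 11
Reactants: 17 (1R,4S,5S)-1-[(2R,6S)-7-[(tert-butyldiphenylsilyl)oxy]-6-methylheptan-2-yl]-4,8-dimethylspiro[4.5]dec-8-en-7-one
Product: 18 (1R,4S,5S,7S)-1-[(2R,6S)-7-[(tert-butyldiphenylsilyl)oxy]-6-methylheptan-2-yl]-4,8-dimethylspiro[4.5]dec-8-en-7-ol
Conditions: (R)-1-methyl-3,3-diphenyltetrahydro-1H,3H-pyrrolo[1,2-c][1,3,2]oxazaborole (0.2 equiv), catecholborane, toluene, −78 °C
Reagents that add atoms: none
Why: Corey–Bakshi–Shibata 1,2-reduction under reagent control, in which the α-methyl alkenyl side (C8) acts as the large group and C6H2 as the small one, so the R catalyst should give the 7S allylic alcohol.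

Step 12
Reactants: 18 (1R,4S,5S,7S)-1-[(2R,6S)-7-[(tert-butyldiphenylsilyl)oxy]-6-methylheptan-2-yl]-4,8-dimethylspiro[4.5]dec-8-en-7-ol
Product: 19 (1R,4S,5S,7S)-1-[(2R,6S)-7-hydroxy-6-methylheptan-2-yl]-4,8-dimethylspiro[4.5]dec-8-en-7-ol
Conditions: Bu4NF, THF, rt
Reagents that add atoms: none
Why: Fluoride-induced desilylation cleaves the silyl ether, and nothing else in the molecule responds to fluoride.

Step 13
Reactants: 19 (1R,4S,5S,7S)-1-[(2R,6S)-7-hydroxy-6-methylheptan-2-yl]-4,8-dimethylspiro[4.5]dec-8-en-7-ol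
Product: 20 [(2S,6R)-6-[(1R,4S,5S,7S)-7-hydroxy-4,8-dimethylspiro[4.5]dec-8-en-1-yl]-2-methylheptyl] acetate
Conditions: vinyl acetate, immobilized Candida antarctica lipase B, t-BuOMe, rt
Reagents that add atoms: vinyl acetate CC(=O)OC=C
Why: Lipase-catalysed transesterification should acylate the unhindered primary hydroxyl and leave the secondary allylic hydroxyl, which is shielded by the C8 methyl and the nearby spiro carbon, free; the loss of acetaldehyde makes it irreversible.

**Compound list**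

1 | (4aS,7S,7aR)-4,7-dimethyl-5,6,7,7a-tetrahydrocyclopenta[c]pyran-1(4aH)-one (nepetalactone) | O1C=C(C)[C@H]2CC[C@H](C)[C@H]2C1=O | starting material
2 | (4S,4aR,7S,7aR)-4,7-dimethylhexahydrocyclopenta[c]pyran-1(3H)-one (dihydronepetalactone) | O1C[C@@H](C)[C@H]2CC[C@H](C)[C@H]2C1=O | intermediate
3 | 1-bromobut-2-yne | CC#CCBr | starting material
4 | (4S,4aR,7S,7aR)-7a-(but-2-yn-1-yl)-4,7-dimethylhexahydrocyclopenta[c]pyran-1(3H)-one | O1C[C@@H](C)[C@H]2CC[C@H](C)[C@@]2(CC#CC)C1=O | intermediate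
5 | (4S,4aR,7S,7aR)-7a-(but-2-yn-1-yl)-4,7-dimethyloctahydrocyclopenta[c]pyran-1-ol (both anomers) | O1C[C@@H](C)[C@H]2CC[C@H](C)[C@@]2(CC#CC)C1O | intermediate
6 | (2S)-2-[(1R,2R,3S)-2-(but-2-yn-1-yl)-2-(2-methoxyethenyl)-3-methylcyclopentyl]propan-1-ol (E/Z mixture) | OC[C@@H](C)[C@H]1CC[C@H](C)[C@@]1(CC#CC)C=COC | intermediate
7 | (2S)-2-[(1R,2R,3S)-2-(but-2-yn-1-yl)-2-(2-methoxyethenyl)-3-methylcyclopentyl]propyl 4-methylbenzenesulfonate | Cc1ccc(cc1)S(=O)(=O)OC[C@@H](C)[C@H]1CC[C@H](C)[C@@]1(CC#CC)C=COC | intermediate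
8 | (R)-3-bromo-2-methylpropan-1-ol | OC[C@@H](C)CBr | starting material
9 | (R)-(3-bromo-2-methylpropoxy)(tert-butyl)diphenylsilane | CC(C)(C)[Si](OC[C@@H](C)CBr)(c1ccccc1)c1ccccc1 | intermediate
10 | [(2R)-3-[(tert-butyldiphenylsilyl)oxy]-2-methylpropyl]magnesium bromide | CC(C)(C)[Si](OC[C@@H](C)C[Mg]Br)(c1ccccc1)c1ccccc1 | intermediate (not isolated)
11 | (S)-4-[(tert-butyldiphenylsilyl)oxy]-3-methylbutan-1-ol | CC(C)(C)[Si](OC[C@@H](C)CCO)(c1ccccc1)c1ccccc1 | intermediate
12 | (S)-(4-bromo-2-methylbutoxy)(tert-butyl)diphenylsilane | CC(C)(C)[Si](OC[C@@H](C)CCBr)(c1ccccc1)c1ccccc1 | intermediate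
13 | [(3S)-4-[(tert-butyldiphenylsilyl)oxy]-3-methylbutyl]magnesium bromide | CC(C)(C)[Si](OC[C@@H](C)CC[Mg]Br)(c1ccccc1)c1ccccc1 | intermediate (not isolated)
14 | tert-butyl{[(2S,6R)-6-[(1R,2R,3S)-2-(but-2-yn-1-yl)-2-(2-methoxyethenyl)-3-methylcyclopentyl]-2-methylheptyl]oxy}diphenylsilane | CC(C)(C)[Si](OC[C@@H](C)CCC[C@@H](C)[C@H]1CC[C@H](C)[C@@]1(CC#CC)C=COC)(c1ccccc1)c1ccccc1 | intermediate
15 | 2-[(1R,2R,5S)-1-(but-2-yn-1-yl)-2-[(2R,6S)-7-[(tert-butyldiphenylsilyl)oxy]-6-methylheptan-2-yl]-5-methylcyclopentyl]acetaldehyde | CC(C)(C)[Si](OC[C@@H](C)CCC[C@@H](C)[C@H]1CC[C@H](C)[C@@]1(CC#CC)CC=O)(c1ccccc1)c1ccccc1 | intermediate (not isolated)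
16 | 2-[(1S,2R,5S)-2-[(2R,6S)-7-[(tert-butyldiphenylsilyl)oxy]-6-methylheptan-2-yl]-5-methyl-1-(2-oxobutyl)cyclopentyl]acetaldehyde | CC(C)(C)[Si](OC[C@@H](C)CCC[C@@H](C)[C@H]1CC[C@H](C)[C@@]1(CC(=O)CC)CC=O)(c1ccccc1)c1ccccc1 | intermediate (not isolated)
17 | (1R,4S,5S)-1-[(2R,6S)-7-[(tert-butyldiphenylsilyl)oxy]-6-methylheptan-2-yl]-4,8-dimethylspiro[4.5]dec-8-en-7-one | CC(C)(C)[Si](OC[C@@H](C)CCC[C@@H](C)[C@H]1CC[C@H](C)[C@@]12CC=C(C)C(=O)C2)(c1ccccc1)c1ccccc1 | intermediate
18 | (1R,4S,5S,7S)-1-[(2R,6S)-7-[(tert-butyldiphenylsilyl)oxy]-6-methylheptan-2-yl]-4,8-dimethylspiro[4.5]dec-8-en-7-ol | CC(C)(C)[Si](OC[C@@H](C)CCC[C@@H](C)[C@H]1CC[C@H](C)[C@@]12CC=C(C)[C@@H](O)C2)(c1ccccc1)c1ccccc1 | intermediate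
19 | (1R,4S,5S,7S)-1-[(2R,6S)-7-hydroxy-6-methylheptan-2-yl]-4,8-dimethylspiro[4.5]dec-8-en-7-ol | OC[C@@H](C)CCC[C@@H](C)[C@H]1CC[C@H](C)[C@@]12CC=C(C)[C@@H](O)C2 | intermediate
20 | [(2S,6R)-6-[(1R,4S,5S,7S)-7-hydroxy-4,8-dimethylspiro[4.5]dec-8-en-1-yl]-2-methylheptyl] acetate | CC(=O)OC[C@@H](C)CCC[C@@H](C)[C@H]1CC[C@H](C)[C@@]12CC=C(C)[C@@H](O)C2 | target

Total step count: 13. Longest linear sequence: 10 steps (steps 1–5 and 9–13).

**Steps most likely to fail**

1. Step 2: the electrophile may enter on the concave face, pushed there by the vicinal C4 methyl, or C-alkylation at the fully substituted ring-fusion carbon may stall. The fallback replaces ring-fusion control by open-chain steric control. From 2, aminolysis with pyrrolidine and AlMe3 would give the ring-opened hydroxy pyrrolidine amide F1, and TBSCl/imidazole would give its tert-butyldimethylsilyl ether F2. Alkylation of the amide enolate (LiN(i-Pr)2, then 3), now directed anti to the large silyloxypropyl group on C1, would give the quaternary amide F3. Cp2Zr(H)Cl would reduce this to the aldehyde F4, methoxymethylenation would give the enol ether F5, and Bu4NF would return to 6.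

2. Step 10: water may add at C8 instead of C7, or the gold-activated alkynal may close a five-membered ring. The fallback uses a tethered hydroxyl in place of carbonyl assistance. From 14, acid hydrolysis alone would give alkynal 15, and NaBH4 would give the alkynol F6. Gold-catalysed 6-exo addition of the hydroxyl to the alkyne, with (Ph3P)AuNTf2, would give the cyclic enol ether F7, and dilute acid would open it to the hydroxy ketone F8. Dess–Martin periodinane would then give keto aldehyde 16, which base would cyclise to 17.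

3. Step 11: reagent control may be eroded by the quaternary carbon next to C6, so that the 7R epimer forms. The fallback uses substrate control followed by inversion. From 17, NaBH4/CeCl3 (Luche reduction) would deliver hydride anti to the pseudoaxial ring substituent on C5. If this gives the 7R alcohol F9, Mitsunobu esterification with 4-nitrobenzoic acid would give the inverted 7S ester F10, and K2CO3/MeOH would return to 18.

**Further compounds**

F1 | step 2 | [(1R,2S,5R)-5-[(2S)-1-hydroxypropan-2-yl]-2-methylcyclopentyl](pyrrolidin-1-yl)methanone | OC[C@@H](C)[C@H]1CC[C@H](C)[C@H]1C(=O)N1CCCC1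
F2 | step 2 | [(1R,2S,5R)-5-[(2S)-1-[(tert-butyldimethylsilyl)oxy]propan-2-yl]-2-methylcyclopentyl](pyrrolidin-1-yl)methanone | CC(C)(C)[Si](C)(C)OC[C@@H](C)[C@H]1CC[C@H](C)[C@H]1C(=O)N1CCCC1
F3 | step 2 | [(1R,2S,5R)-1-(but-2-yn-1-yl)-5-[(2S)-1-[(tert-butyldimethylsilyl)oxy]propan-2-yl]-2-methylcyclopentyl](pyrrolidin-1-yl)methanone | CC(C)(C)[Si](C)(C)OC[C@@H](C)[C@H]1CC[C@H](C)[C@@]1(CC#CC)C(=O)N1CCCC1
F4 | step 2 | (1R,2S,5R)-1-(but-2-yn-1-yl)-5-[(2S)-1-[(tert-butyldimethylsilyl)oxy]propan-2-yl]-2-methylcyclopentane-1-carbaldehyde | CC(C)(C)[Si](C)(C)OC[C@@H](C)[C@H]1CC[C@H](C)[C@@]1(CC#CC)C=O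
F5 | step 2 | tert-butyl{(2S)-2-[(1R,2R,3S)-2-(but-2-yn-1-yl)-2-(2-methoxyethenyl)-3-methylcyclopentyl]propoxy}dimethylsilane | CC(C)(C)[Si](C)(C)OC[C@@H](C)[C@H]1CC[C@H](C)[C@@]1(CC#CC)C=COC
F6 | step 10 | 2-[(1R,2R,5S)-1-(but-2-yn-1-yl)-2-[(2R,6S)-7-[(tert-butyldiphenylsilyl)oxy]-6-methylheptan-2-yl]-5-methylcyclopentyl]ethan-1-ol | CC(C)(C)[Si](OC[C@@H](C)CCC[C@@H](C)[C@H]1CC[C@H](C)[C@@]1(CC#CC)CCO)(c1ccccc1)c1ccccc1
F7 | step 10 | tert-butyl{[(2S,6R)-6-[(1R,4S,5S)-7-ethylidene-4-methyl-8-oxaspiro[4.5]decan-1-yl]-2-methylheptyl]oxy}diphenylsilane | CC(C)(C)[Si](OC[C@@H](C)CCC[C@@H](C)[C@H]1CC[C@H](C)[C@]12CC(=CC)OCC2)(c1ccccc1)c1ccccc1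
F8 | step 10 | 1-[(1S,2R,5S)-2-[(2R,6S)-7-[(tert-butyldiphenylsilyl)oxy]-6-methylheptan-2-yl]-1-(2-hydroxyethyl)-5-methylcyclopentyl]butan-2-one | CC(C)(C)[Si](OC[C@@H](C)CCC[C@@H](C)[C@H]1CC[C@H](C)[C@@]1(CC(=O)CC)CCO)(c1ccccc1)c1ccccc1
F9 | step 11 | (1R,4S,5S,7R)-1-[(2R,6S)-7-[(tert-butyldiphenylsilyl)oxy]-6-methylheptan-2-yl]-4,8-dimethylspiro[4.5]dec-8-en-7-ol | CC(C)(C)[Si](OC[C@@H](C)CCC[C@@H](C)[C@H]1CC[C@H](C)[C@@]12CC=C(C)[C@H](O)C2)(c1ccccc1)c1ccccc1
F10 | step 11 | (1R,4S,5S,7S)-1-[(2R,6S)-7-[(tert-butyldiphenylsilyl)oxy]-6-methylheptan-2-yl]-4,8-dimethylspiro[4.5]dec-8-en-7-yl 4-nitrobenzoate | CC(C)(C)[Si](OC[C@@H](C)CCC[C@@H](C)[C@H]1CC[C@H](C)[C@@]12CC=C(C)[C@@H](OC(=O)c3ccc(cc3)[N+](=O)[O-])C2)(c1ccccc1)c1ccccc1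
A1 | direct plan | ethyl (2E,6S)-2-[(4S)-5-[(tert-butyldimethylsilyl)oxy]-4-methylpentyl]-6-(5-methoxy-4-methylcyclohexa-1,4-dien-1-yl)hept-2-enoate | CC(C)(C)[Si](C)(C)OC[C@@H](C)CCC/C(C(=O)OCC)=C\CC[C@H](C)C1=CCC(C)=C(OC)C1
A2 | direct plan | ethyl (2R,6S)-7-[(tert-butyldimethylsilyl)oxy]-2-[(1R,4S,5S)-7-methoxy-4,8-dimethylspiro[4.5]deca-7,9-dien-1-yl]-6-methylheptanoate | CC(C)(C)[Si](C)(C)OC[C@@H](C)CCC[C@@H](C(=O)OCC)[C@H]1CC[C@H](C)[C@@]12C=CC(C)=C(OC)C2
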